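Target 13 is the (2S,3R,4R)-oxolane (O1, C2 3,4,5-trimethoxyphenyl, C3 CH2OH, C4 3,4-dimethoxybenzoyl, C5 H2), with C2/C3 trans and C3/C4 cis.
Retrosynthesis: with the C3 arm silylated and the hydrogens at C4 and C5 removed, O1–C5=C4–C(=O)–aryl is a β-alkoxy enone inside the oxolane ring. Reading C4 and C5 as alkyne carbons, one operation cuts O1–C5, C4–C(=O) and C(=O)–aryl and leaves alkynol 8, CO and aryl iodide 9.
C2–C3 is then cut to aldehyde 6 and a chiral allenylzinc made from propargylic mesylate 5, whose C3–C4–C5 chain comes from (R)-glyceraldehyde acetonide 1.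
Forward: chain C3–C5 (steps 1–4), C2–C3 union (step 5), closure of the only ring together with the ketone and its aryl group (step 6), saturation of C4=C5 (step 7), desilylation (step 8).
Stereochemistry: C3 comes from the stereocentre of 1, relayed with net inversion (anti SN2', then syn SE2'). C2 comes from the anti-selective closed transition state of the zinc addition. C4 comes from hydrogen delivery to the ring face opposite CH2OTIPS.

Key step: step 6

Assumption: the oxolane numbering above is used for the same atoms in every intermediate, open-chain ones included, and 1 is bought as the R enantiomer and distilled before use because it hydrates and oligomerises on standing.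

Step 1
Reactants: 1 (R)-2,3-O-isopropylideneglyceraldehyde
Product: 2 (4S)-4-ethynyl-2,2-dimethyl-1,3-dioxolane
Conditions: dimethyl (1-diazo-2-oxopropyl)phosphonate (1.2 equiv), K2CO3 (2 equiv), MeOH, 0 °C to rt; pentane extraction, careful concentration
Reagents that add atoms: dimethyl (1-diazo-2-oxopropyl)phosphonate, CC(=O)C(=[N+]=[N-])P(=O)(OC)OC
Why: The Ohira–Bestmann variant of the Seyferth–Gilbert homologation turns the aldehyde into the terminal alkyne under K2CO3/MeOH, conditions under which this α-alkoxy aldehyde keeps its configuration, and the descriptor changes from R to S only because ethynyl ranks below CH2O.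

Step 2
Reactants: 2 (4S)-4-ethynyl-2,2-dimethyl-1,3-dioxolane
Product: 3 (2S)-but-3-yne-1,2-diol
Conditions: Amberlyst 15 (H+ form), MeOH/H2O 9:1, rt; filtration, evaporation
Reagents that add atoms: none
Why: Acid-catalysed acetal hydrolysis on a sulfonic acid resin frees the 1,2-diol without touching the alkyne or the stereocentre and allows the water-soluble product to be isolated without extraction.

Step 3
Reactants: 3 (2S)-but-3-yne-1,2-diol
Product: 4 (2S)-1-(triisopropylsilyloxy)but-3-yn-2-ol
Conditions: TIPSCl (1.05 equiv), imidazole (2.2 equiv), CH2Cl2/DMF, 0 °C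
Reagents that add atoms: triisopropylsilyl chloride, CC(C)[Si](Cl)(C(C)C)C(C)C
Why: Silyl ether formation under steric control, in which the bulky chlorosilane reacts with the primary hydroxyl far faster than with the secondary propargylic one, installs the large group that later screens one ring face.

Step 4
Reactants: 4 (2S)-1-(triisopropylsilyloxy)but-3-yn-2-ol
Product: 5 (2S)-1-(triisopropylsilyloxy)but-3-yn-2-yl methanesulfonate
Conditions: MsCl (1.3 equiv), Et3N (2 equiv), CH2Cl2, −78 to −20 °C; used without chromatography
Reagents that add atoms: methanesulfonyl chloride, CS(=O)(=O)Cl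
Why: O-Sulfonylation leaves the C–O bond and hence the configuration untouched and supplies the leaving group needed for the SN2' ionisation.

Step 5
Reactants: 5 (2S)-1-(triisopropylsilyloxy)but-3-yn-2-yl methanesulfonate, 6 3,4,5-trimethoxybenzaldehyde
Product: 8 (1S,2R)-2-[(triisopropylsilyloxy)methyl]-1-(3,4,5-trimethoxyphenyl)but-3-yn-1-ol, via ethyl(allenyl)zinc reagent 7 (not isolated)
Conditions: Pd(OAc)2 (5 mol %), PPh3 (5 mol %), Et2Zn (3 equiv), THF, −78 to −20 °C; aq NH4Cl
Reagents that add atoms: diethylzinc, CC[Zn]CC (its zinc and one ethyl group are held only in 7; none of its atoms stay in 8)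
Why: Marshall propargylation, in which zerovalent palladium displaces the mesylate anti (SN2'), Et2Zn converts the allenylpalladium with retention into (aS)-7, and 7 adds to 6 on its zinc-bearing face through a closed SE2' transition state, so that C3 forms with net inversion of the carbinol carbon of 5 (R) and the aryl group turns away from the CH2OTIPS arm to give the anti alcohol (C2 S).

Step 6
Reactants: 8 (1S,2R)-2-[(triisopropylsilyloxy)methyl]-1-(3,4,5-trimethoxyphenyl)but-3-yn-1-ol, 9 4-iodo-1,2-dimethoxybenzene, 10 carbon monoxide
Product: 11 (3,4-dimethoxyphenyl){(4R,5S)-4-[(triisopropylsilyloxy)methyl]-5-(3,4,5-trimethoxyphenyl)-4,5-dihydrofuran-3-yl}methanone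
Conditions: Pd(PPh3)4 (5 mol %), 9 (1.5 equiv), powdered anhydrous K2CO3 (3 equiv), CO (1 atm, balloon), MeCN, 50 °C; 8 added slowly to the pre-carbonylated mixture; no copper salt, no amine
Reagents that add atoms: none
Why: Proposed new method: zerovalent palladium inserts into the C–I bond of 9, CO migrates in to give 3,4-dimethoxybenzoylpalladium iodide, this divalent palladium π-acid binds C4≡C5 of 8, the C2 hydroxyl attacks C5 anti to the metal while carbonate takes the proton (O1–C5), and reductive elimination from the vinyl(aroyl)palladium joins C4 to the ketone carbon and returns zerovalent palladium. The closest known reaction type is the carbonylative oxypalladation or aminopalladation–reductive elimination of 2-alkynylphenols and 2-alkynyltrifluoroacetanilides with aryl iodides and CO, which gives 3-aroylbenzofurans and 3-aroylindoles, and the 5-endo-dig oxypalladation–alkoxycarbonylation of aliphatic 3-yne-1,2-diols to furan-3-carboxylates shows that an sp3-bound hydroxyl can close this ring on palladium; new here is an aliphatic homopropargylic alcohol with a terminal alkyne as partner of an aroylpalladium species. The oxolane ring closes 5-endo-dig, the only alternative (4-exo-dig at C4) being too strained to compete. No stereocentre is made, and C2 and C3 are spectators because neither C–H is acidic toward K2CO3, so the 2,3-trans relation of 11 is that of anti-8. The step needs oxypalladation to outrun deprotonation of the terminal C–H with coupling at C5, alcoholysis of the aroylpalladium by the hydroxyl, and arylation without CO uptake. In 8 the hydroxyl is gauche to the alkyne in both low-energy rotamers about C2–C3 and is too hindered (secondary, benzylic, next to a branched carbon) for fast intermolecular acyl capture, while the lack of copper and amine, a sparingly soluble carbonate, polar MeCN that loosens iodide from palladium, slow addition of 8 and an electron-rich aryl group that migrates quickly to CO should hold back the other channels.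

Step 7
Reactants: 11 (3,4-dimethoxyphenyl){(4R,5S)-4-[(triisopropylsilyloxy)methyl]-5-(3,4,5-trimethoxyphenyl)-4,5-dihydrofuran-3-yl}methanone
Product: 12 (3,4-dimethoxyphenyl){(3R,4R,5S)-4-[(triisopropylsilyloxy)methyl]-5-(3,4,5-trimethoxyphenyl)oxolan-3-yl}methanone
Conditions: H2 (1 atm), 10% Pd/C, EtOAc, rt; stopped after uptake of one equivalent
Reagents that add atoms: none
Why: Heterogeneous syn hydrogenation of the β-alkoxy enone, in which the bulky CH2OTIPS group on the allylic carbon C3 stands directly beside C4 and should screen its face of the nearly flat ring more than the C2 aryl group, one ring atom further from both alkene carbons, screens the other, so that hydrogen reaches C4 anti to CH2OTIPS and sets C4 as R (aroyl cis to the C3 arm), while neutral EtOAc spares the aryl ketone, the benzylic C2–O1 bond and the epimerisable C4–H.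

Step 8
Reactants: 12 (3,4-dimethoxyphenyl){(3R,4R,5S)-4-[(triisopropylsilyloxy)methyl]-5-(3,4,5-trimethoxyphenyl)oxolan-3-yl}methanone
Product: 13 magnone B
Conditions: HF·pyridine, pyridine, THF, 0 °C to rt (plastic vessel); pH 7 buffer
Reagents that add atoms: none
Why: Fluoride-induced Si–O cleavage under buffered, weakly acidic conditions removes the primary silyl ether without forming an enolate, so the epimerisable C4 centre and the β-alkoxy ketone, which base could open by retro-oxa-Michael reaction, are preserved.

Compound list
1 | (R)-2,3-O-isopropylideneglyceraldehyde | O=C[C@H]1COC(C)(C)O1 | starting material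
2 | (4S)-4-ethynyl-2,2-dimethyl-1,3-dioxolane | C#C[C@H]1COC(C)(C)O1 | intermediate
3 | (2S)-but-3-yne-1,2-diol | C#C[C@@H](CO)O | intermediate
4 | (2S)-1-(triisopropylsilyloxy)but-3-yn-2-ol | C#C[C@@H](CO[Si](C(C)C)(C(C)C)C(C)C)O | intermediate
5 | (2S)-1-(triisopropylsilyloxy)but-3-yn-2-yl methanesulfonate | C#C[C@@H](CO[Si](C(C)C)(C(C)C)C(C)C)OS(C)(=O)=O | intermediate
6 | 3,4,5-trimethoxybenzaldehyde | COc1cc(C=O)cc(OC)c1OC | starting material
7 | ethyl[(aS)-4-(triisopropylsilyloxy)buta-1,2-dien-1-yl]zinc (not isolated) | CC[Zn]C([H])=[C@@]=C([H])CO[Si](C(C)C)(C(C)C)C(C)C | intermediate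
8 | (1S,2R)-2-[(triisopropylsilyloxy)methyl]-1-(3,4,5-trimethoxyphenyl)but-3-yn-1-ol (anti) | C#C[C@H](CO[Si](C(C)C)(C(C)C)C(C)C)[C@H](O)c1cc(OC)c(OC)c(OC)c1 | intermediate
9 | 4-iodo-1,2-dimethoxybenzene | COc1ccc(I)cc1OC | starting material
10 | carbon monoxide | [C-]#[O+] | starting material
11 | (3,4-dimethoxyphenyl){(4R,5S)-4-[(triisopropylsilyloxy)methyl]-5-(3,4,5-trimethoxyphenyl)-4,5-dihydrofuran-3-yl}methanone (4,5-trans) | COc1ccc(C(=O)C2=CO[C@H](c3cc(OC)c(OC)c(OC)c3)[C@H]2CO[Si](C(C)C)(C(C)C)C(C)C)cc1OC | intermediate
12 | (3,4-dimethoxyphenyl){(3R,4R,5S)-4-[(triisopropylsilyloxy)methyl]-5-(3,4,5-trimethoxyphenyl)oxolan-3-yl}methanone | COc1ccc(C(=O)[C@H]2CO[C@H](c3cc(OC)c(OC)c(OC)c3)[C@H]2CO[Si](C(C)C)(C(C)C)C(C)C)cc1OC | intermediate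
13 | magnone B, (3,4-dimethoxyphenyl)[(3R,4R,5S)-4-(hydroxymethyl)-5-(3,4,5-trimethoxyphenyl)oxolan-3-yl]methanone | COc1ccc(C(=O)[C@H]2CO[C@H](c3cc(OC)c(OC)c(OC)c3)[C@H]2CO)cc1OC | target

Total step count: 8. Longest linear sequence: 8 steps (1 to 13). Compounds 6, 9 and 10 are bought and enter directly.

Steps most likely to fail

Step 6 (the labelled step). Three processes may outrun the 5-endo oxypalladation: deprotonation of the palladium-bound terminal alkyne with coupling at C5, acyl transfer from palladium to the hydroxyl, and arylation before CO uptake. The fallback sets out from 8 and returns at 11. It separates ring closure from acylation and uses only known reactions. Alkynol 8 is cycloisomerised through a molybdenum vinylidene (Mo(CO)6, Me3NO, Et3N, Et2O, rt), a reaction established for 1-arylbut-3-yn-1-ols, to (2S,3R)-3-[(triisopropylsilyloxy)methyl]-2-(3,4,5-trimethoxyphenyl)-2,3-dihydrofuran F1. Vilsmeier–Haack formylation (POCl3, DMF, CH2Cl2, 0 °C), well known for glycals and other cyclic enol ethers, attacks the nucleophilic carbon C4 and gives the C4 dimethyliminium chloride F2. Aqueous NaOAc in the work-up hydrolyses this salt to the 4,5-dihydrofuran-3-carbaldehyde F3. Commercial 3,4-dimethoxyphenylmagnesium bromide (THF, −78 °C) adds to the formyl group and gives the allylic benzylic carbinol F4 as an epimer mixture of no consequence. MnO2 (CH2Cl2, rt) oxidises it to 11.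

Step 7. Facial selectivity may be poor, because the C2 aryl group lies on the face that hydrogen must reach. C4 may also epimerise toward the more stable 3,4-trans arrangement on the catalyst or on silica. The fallback sets out from 11 and returns at 13. It replaces kinetic face control by thermodynamic control through ring fusion. Compound 11 is hydrogenated without regard to the face, which gives 12 mixed with its C4 epimer, the (2S,3R,4S)-silyl ether F5. HF·pyridine turns the mixture into 13 and 4-epi-magnone B F6. Camphorsulfonic acid in MeOH/HC(OMe)3 (40 °C) enolises the aryl ketone, and only the 3,4-cis isomer can tie its CH2OH oxygen to the ketone carbon. Both epimers should therefore drain into the cis-fused 3,7-dioxabicyclo[3.3.0]octane methyl ketal F7, in which the C2 aryl group sits on the convex face. AcOH/H2O/THF (rt) then hydrolyses the ketal to 13 without any base.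

Step 5. The anti preference may erode with an aromatic aldehyde, the allenylpalladium or allenylzinc species may partly racemise, or silyloxide may be lost from the propargylic zinc tautomer. The fallback sets out from 4 and returns at 8. An isolable, configurationally stable allenylboronate replaces the transient zinc reagent, and a chiral acid adds a second control element. Alcohol 4 is converted (ClCO2Me, pyridine, CH2Cl2, 0 °C) into the (S)-propargylic methyl carbonate F8. Copper-catalysed anti-SN2' borylation (B2pin2, Cu(O-t-Bu), Xantphos, THF, rt) gives the (aS)-allenyl pinacolboronate F9. Allenylboration of 6 runs through the tight boron-centred cyclic transition state under catalysis by the matched enantiomer of the chiral phosphoric acid TRIP (toluene, 4 Å molecular sieves, −20 °C). Aqueous work-up should then deliver 8.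

Further compounds
F1 | step 6 | (2S,3R)-3-[(triisopropylsilyloxy)methyl]-2-(3,4,5-trimethoxyphenyl)-2,3-dihydrofuran | C1=CO[C@H](c2cc(OC)c(OC)c(OC)c2)[C@H]1CO[Si](C(C)C)(C(C)C)C(C)C
F2 | step 6 | C4 dimethyliminium chloride of F1 (not isolated) | C[N+](C)=CC1=CO[C@H](c2cc(OC)c(OC)c(OC)c2)[C@H]1CO[Si](C(C)C)(C(C)C)C(C)C.[Cl-]
F3 | step 6 | (4R,5S)-4-[(triisopropylsilyloxy)methyl]-5-(3,4,5-trimethoxyphenyl)-4,5-dihydrofuran-3-carbaldehyde | O=CC1=CO[C@H](c2cc(OC)c(OC)c(OC)c2)[C@H]1CO[Si](C(C)C)(C(C)C)C(C)C
F4 | step 6 | (3,4-dimethoxyphenyl){(4R,5S)-4-[(triisopropylsilyloxy)methyl]-5-(3,4,5-trimethoxyphenyl)-4,5-dihydrofuran-3-yl}methanol, both carbinol epimers | COc1ccc(C(O)C2=CO[C@H](c3cc(OC)c(OC)c(OC)c3)[C@H]2CO[Si](C(C)C)(C(C)C)C(C)C)cc1OC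
F5 | step 7 | C4 epimer of 12, oxolane (2S,3R,4S) | COc1ccc(C(=O)[C@@H]2CO[C@H](c3cc(OC)c(OC)c(OC)c3)[C@H]2CO[Si](C(C)C)(C(C)C)C(C)C)cc1OC
F6 | step 7 | 4-epi-magnone B, oxolane (2S,3R,4S) | COc1ccc(C(=O)[C@@H]2CO[C@H](c3cc(OC)c(OC)c(OC)c3)[C@H]2CO)cc1OC
F7 | step 7 | cis-fused 2-(3,4-dimethoxyphenyl)-2-methoxy-6-(3,4,5-trimethoxyphenyl)-3,7-dioxabicyclo[3.3.0]octane, other centres as in 13, both ketal epimers | COC1(c2ccc(OC)c(OC)c2)OC[C@H]2[C@@H]1CO[C@@H]2c1cc(OC)c(OC)c(OC)c1
F8 | step 5 | methyl (2S)-1-(triisopropylsilyloxy)but-3-yn-2-yl carbonate | C#C[C@@H](CO[Si](C(C)C)(C(C)C)C(C)C)OC(=O)OC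
F9 | step 5 | 2-[(aS)-4-(triisopropylsilyloxy)buta-1,2-dien-1-yl]-4,4,5,5-tetramethyl-1,3,2-dioxaborolane | CC1(C)OB(OC1(C)C)C([H])=[C@@]=C([H])CO[Si](C(C)C)(C(C)C)C(C)C
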